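**Retrosynthetic overview**

1. The target is a 5,6,7,8-tetrahydrochromone, and the plan rests on its carbocycle C4a–C5–C6–C7–C8–C8a. The cis 5,6-diol (5S,6S) is C3/C4 of 2-deoxy-D-ribose, C4a is the sugar C2 methylene beside the C8a carbonyl carbon (sugar C1), and the trans C7-OH/C8-Cl pair is a masked C7=C8 alkene.
2. Disconnections: C8–Cl/C7–OH ⇒ 7,8-epoxide cis to the C5/C6 oxygens ⇒ trans bromohydrin of C7=C8. Pyranone (O1–C8a and C4–C4a bonds) ⇒ enol silane of a cyclohexenone plus an acylketene from an arylethyl dioxinone (isovanillin and 2,2,6-trimethyl-4H-1,3-dioxin-4-one). C7=C8 ⇒ ring-closing metathesis of a 1,7-diene (sugar acetonide, vinyl Grignard at C1, methylenation at C5).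
3. Ring order: carbocycle first (step 6), pyranone second (step 14); the aryl ring comes with isovanillin.
4. Remark on the chemistry: the acetonide stays until the last step, because a free 5,6-diol beside C7=C8 would be expected to dehydrate to the aromatic chromone under acid. The epoxide is therefore placed cis to the acetonide by bromohydrin formation and closure. The carbinol that becomes C8a is carried as both epimers until step 8.

Key step: step 6

**Route**

Step 1
Reactants: 1 2-deoxy-D-ribose
Product: 2 2-deoxy-3,4-O-isopropylidene-D-erythro-pentopyranose (lactol, both anomers)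
Conditions: 2-methoxypropene, PPTS (cat.), EtOAc, 0 °C → rt
Reagents that add atoms: 2-methoxypropene, COC(C)=C
Why: Acid-catalysed acetonide formation (transacetalisation with an enol ether): in the pyranose form the cis C3/C4 diol is the only pair that can close a five-membered ketal, which should leave the anomeric hydroxyl free and touch no stereocentre.

Step 2
Reactants: 2 2-deoxy-3,4-O-isopropylidene-D-erythro-pentopyranose; 3 vinylmagnesium bromide
Product: 4 1-[(4S,5R)-5-(hydroxymethyl)-2,2-dimethyl-1,3-dioxolan-4-yl]but-3-en-2-ol (both carbinol epimers)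
Conditions: CH2=CHMgBr (3 equiv), THF, 0 °C → rt; aqueous work-up
Reagents that add atoms: none
Why: Grignard addition to the aldehyde released by ring opening of the lactol magnesium alkoxide; the new carbinol carbon (later C8a) is expected as both epimers, which does not matter because step 8 oxidises it.

Step 3
Reactants: 4 diol
Product: 5 bis(triethylsilyl) ether of 4
Conditions: Et3SiCl, imidazole, CH2Cl2, 0 °C → rt
Reagents that add atoms: chlorotriethylsilane, CC[Si](Cl)(CC)CC
Why: Silyl ether formation on both hydroxyls; triethylsilyl is chosen because its primary ether can be oxidised directly in step 4 while the secondary one stays.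

Step 4
Reactants: 5 bis(triethylsilyl) ether
Product: 6 (4S,5S)-2,2-dimethyl-5-[2-(triethylsilyloxy)but-3-enyl]-1,3-dioxolane-4-carbaldehyde (both silyloxy epimers)
Conditions: (COCl)2, DMSO, CH2Cl2, −78 → −35 °C; then Et3N, −78 → 0 °C
Reagents that add atoms: none
Why: Swern oxidation run on the bis-silyl ether: the chlorosulfonium reagent cleaves and oxidises the unhindered primary triethylsilyl ether selectively and leaves the secondary allylic one, and the low temperature should keep the alpha-alkoxy aldehyde carbon (sugar C4) from epimerising.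

Step 5
Reactants: 6 aldehyde
Product: 7 (4S,5R)-2,2-dimethyl-4-[2-(triethylsilyloxy)but-3-enyl]-5-vinyl-1,3-dioxolane (both silyloxy epimers)
Conditions: Ph3PCH3Br, KN(SiMe3)2, THF, −78 → 0 °C
Reagents that add atoms: methyltriphenylphosphonium bromide, C[P+](c1ccccc1)(c1ccccc1)c1ccccc1.[Br-]
Why: Wittig methylenation with the non-stabilised ylide at low temperature, which should turn the aldehyde into the second terminal vinyl group without epimerising the adjacent dioxolane carbon.

Step 6
Reactants: 7 silyl-protected 1,7-diene
Product: 8 triethylsilyl ether of (4R,5S)-4,5-(isopropylidenedioxy)cyclohex-2-en-1-ol (both C1 epimers)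
Conditions: second-generation Grubbs catalyst RuCl2(=CHPh)(PCy3)(H2IMes) (3 mol%), CH2Cl2 (0.01 M), 40 °C
Reagents that add atoms: none
Why: Ring-closing olefin metathesis by the metallacyclobutane mechanism: the ruthenium benzylidene exchanges onto one terminal vinyl group of 7, the new alkylidene adds intramolecularly to the second vinyl group to give a ruthenacyclobutane, and cycloreversion releases cyclohexene 8 while ethene leaves and drives the cycle. The closest known reaction type is the ring-closing metathesis of carbohydrate-derived 1,7-dienes with allylic oxygen substituents to polyoxygenated cyclohexenes. The one ring formed is the six-membered carbocycle, closed by making the C7=C8 double bond (target numbering) between the Grignard-derived and the Wittig-derived vinyl CH carbons, with the ring enforcing the Z alkene. No stereocentre is created: C5 and C6 come unchanged from sugar C3 and C4, and both C8a-carbinol epimers should cyclise. The selectivity needed is cyclisation over intermolecular metathesis, which is secured by high dilution, by the two unhindered monosubstituted alkenes and by the cis-dioxolane that holds the two chain ends on the same side.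

Step 7
Reactants: 8 cyclohexenyl triethylsilyl ether
Product: 9 (4R,5S)-4,5-(isopropylidenedioxy)cyclohex-2-en-1-ol (both C1 epimers)
Conditions: HF·pyridine, pyridine, THF, 0 °C → rt
Reagents that add atoms: none
Why: Fluoride-induced desilylation (strong Si–F bond); pyridine-buffered HF should spare the acetonide.

Step 8
Reactants: 9 cyclohexenol
Product: 10 (4R,5S)-4,5-(isopropylidenedioxy)cyclohex-2-en-1-one
Conditions: MnO2 (activated, excess), CH2Cl2, rt
Reagents that add atoms: none
Why: Allylic alcohol oxidation with MnO2: both carbinol epimers converge on one enone, so the uncontrolled centre disappears and the carbonyl carbon (C8a) has its only enolisable methylene (C4a) on the side away from the alkene.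

Step 9
Reactants: 10 enone
Product: 11 (5R,6S)-2-(tert-butyldimethylsilyloxy)-5,6-(isopropylidenedioxy)cyclohexa-1,3-diene
Conditions: TBSOTf, Et3N, CH2Cl2, −78 → 0 °C
Reagents that add atoms: tert-butyldimethylsilyl trifluoromethanesulfonate, CC(C)(C)[Si](C)(C)OS(=O)(=O)C(F)(F)F
Why: Soft enolisation to a silyl enol ether (silyl triflate and amine): O-silylation followed by loss of a C4a proton gives the cross-conjugated 2-silyloxydiene without a free enolate, which should avoid beta-elimination of the C5 acetonide oxygen.

Step 10
Reactants: 12 isovanillin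
Product: 13 5-formyl-2-methoxyphenyl pivalate
Conditions: PivCl, Et3N, DMAP (cat.), CH2Cl2, 0 °C → rt
Reagents that add atoms: pivaloyl chloride, CC(C)(C)C(Cl)=O
Why: Acylation of the phenol to its pivalate ester; the ester shields the phenol from the acylketene of step 14 and makes the aryl ring too electron-poor to compete for NBS in step 15.

Step 11
Reactants: 13 aldehyde pivalate
Product: 14 5-(hydroxymethyl)-2-methoxyphenyl pivalate
Conditions: NaBH4, MeOH, 0 °C
Reagents that add atoms: none
Why: Chemoselective borohydride reduction of the aldehyde, which the hindered aryl ester should survive at 0 °C.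

Step 12
Reactants: 14 benzylic alcohol
Product: 15 5-(bromomethyl)-2-methoxyphenyl pivalate
Conditions: PBr3, CH2Cl2, 0 °C
Reagents that add atoms: phosphorus tribromide, BrP(Br)Br
Why: Conversion of the benzylic alcohol into the bromide through its bromophosphite (SN2 by bromide).

Step 13
Reactants: 16 2,2,6-trimethyl-4H-1,3-dioxin-4-one; 15 benzylic bromide
Product: 18 6-[2-(4-methoxy-3-pivaloyloxyphenyl)ethyl]-2,2-dimethyl-4H-1,3-dioxin-4-one, via lithium dienolate 17 (not isolated)
Conditions: LiN(iPr)2, THF/DMPU, −78 °C; then 15, −78 → −20 °C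
Reagents that add atoms: none
Why: Alkylation of the extended lithium dienolate of the dioxinone at its exocyclic (gamma) carbon by a reactive benzylic bromide (vinylogous enolate alkylation), with DMPU to raise reactivity; the stabilised dienolate should not attack the hindered pivalate at low temperature.

Step 14
Reactants: 11 silyloxydiene; 18 arylethyl dioxinone
Product: 21 (5S,6R)-5,6-(isopropylidenedioxy)-2-[2-(4-methoxy-3-pivaloyloxyphenyl)ethyl]-5,6-dihydro-4H-chromen-4-one, via acylketene 19 (not isolated), via silyl ketal cycloadduct 20 (not isolated)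
Conditions: toluene, 110 °C (slow addition of 18); then PPTS (cat.), rt
Reagents that add atoms: none
Why: Proposed new method: thermolysis of the dioxinone (retro-[4+2], loss of acetone) releases acylketene 19, whose electron-poor 1-oxadiene should add across the electron-rich C4a=C8a enol silane bond of 11 in an inverse-demand hetero-Diels–Alder reaction (nucleophilic C4a to the ketene carbon, acyl oxygen to C8a), and silyl ketal 20 should then lose silanol under mild acid to give the gamma-pyrone, with no lasting stereocentre formed; the closest known reaction type is the [4+2] addition of dioxinone-derived acylketenes to alkyl enol ethers, which gives 2-alkoxy-2,3-dihydro-4-pyranones that eliminate alcohol to 4-pyranones, together with the formation of tetrahydrochromones from enamines and diketene.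

Step 15
Reactants: 21 dihydrochromenone acetonide with C7=C8
Product: 22 trans bromohydrin: 7-bromo (trans to the acetonide oxygens) and 8-hydroxy (cis to them) derivative of the 5,6-acetonide tetrahydrochromenone, pivalate retained
Conditions: NBS, THF/H2O, 0 °C, dark
Reagents that add atoms: N-bromosuccinimide, O=C1CCC(=O)N1Br; water, O
Why: Bromohydrin formation (electrophilic anti addition of Br and OH): the bromonium ion should form on the alkene face away from the cis-fused acetonide and be opened by water from the acetonide face, most likely at allylic C8, so that OH and Br are trans; the regioisomeric trans bromohydrin would lead to the same epoxide in step 16.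

Step 16
Reactants: 22 trans bromohydrin
Product: 24 7,8-epoxy-5,6-(isopropylidenedioxy)-2-[2-(3-hydroxy-4-methoxyphenyl)ethyl]-5,6,7,8-tetrahydro-4H-chromen-4-one (epoxide oxygen cis to the acetonide oxygens), via epoxide pivalate 23 (not isolated)
Conditions: K2CO3, MeOH, 0 °C → rt
Reagents that add atoms: none
Why: Intramolecular Williamson etherification: the alkoxide displaces the trans bromide with inversion, which puts the epoxide oxygen on the face of the acetonide oxygens, and the same carbonate/methanol medium removes the aryl pivalate by transesterification.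

Step 17
Reactants: 24 epoxy acetonide phenol
Product: 26 (5S,6S,7S,8R)-8-chloro-5,6,7-trihydroxy-2-[2-(3-hydroxy-4-methoxyphenyl)ethyl]-5,6,7,8-tetrahydro-4H-chromen-4-one, via chlorohydrin acetonide 25 (not isolated)
Conditions: conc. aq. HCl, THF, 0 °C → rt
Reagents that add atoms: hydrogen chloride, Cl
Why: Acid-promoted SN2 opening of the epoxide by chloride at C8, the carbon allylic to the pyranone and not flanked by the C6 oxygen, with inversion gives the 8-chloride trans to the retained 7-hydroxyl (fixing 7S,8R), and the aqueous acid then hydrolyses the acetonide (ketal hydrolysis) to free the 5,6-diol.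

**Compound list**

1 | 2-deoxy-D-ribose, (3S,4R)-3,4,5-trihydroxypentanal (open-chain form drawn) | O=CC[C@H](O)[C@H](O)CO | starting material
2 | 2-deoxy-3,4-O-isopropylidene-D-erythro-pentopyranose (lactol, both anomers) | OC1C[C@@H]2OC(C)(C)O[C@@H]2CO1 | intermediate
3 | vinylmagnesium bromide | C=C[Mg]Br | starting material
4 | 1-[(4S,5R)-5-(hydroxymethyl)-2,2-dimethyl-1,3-dioxolan-4-yl]but-3-en-2-ol (both carbinol epimers) | C=CC(O)C[C@@H]1OC(C)(C)O[C@@H]1CO | intermediate
5 | bis(triethylsilyl) ether of 4 | C=CC(O[Si](CC)(CC)CC)C[C@@H]1OC(C)(C)O[C@@H]1CO[Si](CC)(CC)CC | intermediate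
6 | (4S,5S)-2,2-dimethyl-5-[2-(triethylsilyloxy)but-3-enyl]-1,3-dioxolane-4-carbaldehyde (both silyloxy epimers) | C=CC(O[Si](CC)(CC)CC)C[C@@H]1OC(C)(C)O[C@@H]1C=O | intermediate
7 | (4S,5R)-2,2-dimethyl-4-[2-(triethylsilyloxy)but-3-enyl]-5-vinyl-1,3-dioxolane (both silyloxy epimers; metathesis precursor) | C=CC(O[Si](CC)(CC)CC)C[C@@H]1OC(C)(C)O[C@@H]1C=C | intermediate
8 | triethylsilyl ether of (4R,5S)-4,5-(isopropylidenedioxy)cyclohex-2-en-1-ol (both C1 epimers; metathesis product) | CC[Si](CC)(CC)OC1C=C[C@H]2OC(C)(C)O[C@H]2C1 | intermediate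
9 | (4R,5S)-4,5-(isopropylidenedioxy)cyclohex-2-en-1-ol (both C1 epimers) | OC1C=C[C@H]2OC(C)(C)O[C@H]2C1 | intermediate
10 | (4R,5S)-4,5-(isopropylidenedioxy)cyclohex-2-en-1-one | O=C1C=C[C@H]2OC(C)(C)O[C@H]2C1 | intermediate
11 | (5R,6S)-2-(tert-butyldimethylsilyloxy)-5,6-(isopropylidenedioxy)cyclohexa-1,3-diene | CC(C)(C)[Si](C)(C)OC1=C[C@@H]2OC(C)(C)O[C@@H]2C=C1 | intermediate
12 | isovanillin (3-hydroxy-4-methoxybenzaldehyde) | COc1ccc(C=O)cc1O | starting material
13 | 5-formyl-2-methoxyphenyl pivalate | COc1ccc(C=O)cc1OC(=O)C(C)(C)C | intermediate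
14 | 5-(hydroxymethyl)-2-methoxyphenyl pivalate | COc1ccc(CO)cc1OC(=O)C(C)(C)C | intermediate
15 | 5-(bromomethyl)-2-methoxyphenyl pivalate | COc1ccc(CBr)cc1OC(=O)C(C)(C)C | intermediate
16 | 2,2,6-trimethyl-4H-1,3-dioxin-4-one | CC1=CC(=O)OC(C)(C)O1 | starting material
17 | lithium dienolate of 16 (lithium 2,2-dimethyl-6-methylidene-1,3-dioxin-4-olate) | [Li+].C=C1C=C([O-])OC(C)(C)O1 | intermediate
18 | 6-[2-(4-methoxy-3-pivaloyloxyphenyl)ethyl]-2,2-dimethyl-4H-1,3-dioxin-4-one | COc1ccc(CCC2=CC(=O)OC(C)(C)O2)cc1OC(=O)C(C)(C)C | intermediate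
19 | acylketene 5-(4-methoxy-3-pivaloyloxyphenyl)-3-oxopent-1-en-1-one | COc1ccc(CCC(=O)C=C=O)cc1OC(=O)C(C)(C)C | intermediate
20 | silyl ketal cycloadduct: 8a-(tert-butyldimethylsilyloxy)-4a,8a-dihydro precursor of 21 (C4a and C8a not defined) | COc1ccc(CCC2=CC(=O)C3C(O2)(O[Si](C)(C)C(C)(C)C)C=C[C@H]4OC(C)(C)O[C@@H]34)cc1OC(=O)C(C)(C)C | intermediate
21 | (5S,6R)-5,6-(isopropylidenedioxy)-2-[2-(4-methoxy-3-pivaloyloxyphenyl)ethyl]-5,6-dihydro-4H-chromen-4-one | COc1ccc(CCc2cc(=O)c3c(o2)C=C[C@H]4OC(C)(C)O[C@@H]34)cc1OC(=O)C(C)(C)C | intermediate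
22 | trans bromohydrin of 21: 7-bromo trans and 8-hydroxy cis to the 5,6-acetonide oxygens, pivalate retained | COc1ccc(CCc2cc(=O)c3c(o2)[C@@H](O)[C@H](Br)[C@H]4OC(C)(C)O[C@@H]34)cc1OC(=O)C(C)(C)C | intermediate
23 | 7,8-epoxide pivalate (epoxide oxygen cis to the acetonide oxygens) | COc1ccc(CCc2cc(=O)c3c(o2)[C@H]5O[C@H]5[C@H]4OC(C)(C)O[C@@H]34)cc1OC(=O)C(C)(C)C | intermediate
24 | 7,8-epoxy-5,6-(isopropylidenedioxy)-2-[2-(3-hydroxy-4-methoxyphenyl)ethyl]-5,6,7,8-tetrahydro-4H-chromen-4-one (epoxide oxygen cis to the acetonide oxygens) | COc1ccc(CCc2cc(=O)c3c(o2)[C@H]5O[C@H]5[C@H]4OC(C)(C)O[C@@H]34)cc1O | intermediate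
25 | chlorohydrin acetonide: 8-chloro-7-hydroxy-5,6-(isopropylidenedioxy) compound with the target configuration | COc1ccc(CCc2cc(=O)c3c(o2)[C@H](Cl)[C@@H](O)[C@H]4OC(C)(C)O[C@@H]34)cc1O | intermediate
26 | (5S,6S,7S,8R)-8-chloro-5,6,7-trihydroxy-2-[2-(3-hydroxy-4-methoxyphenyl)ethyl]-5,6,7,8-tetrahydro-4H-chromen-4-one | COc1ccc(CCc2cc(=O)c3c(o2)[C@H](Cl)[C@@H](O)[C@@H](O)[C@H]3O)cc1O | target

**Step count and risks**

Total step count: 17. Longest linear sequence: 13 steps (steps 1–9 and 14–17 from 2-deoxy-D-ribose); the side-chain branch (steps 10–13) joins at step 14.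

Steps most likely to fail:

1. Step 14 (the proposed new method). The acylketene may dimerise or add to the silyloxydiene in another mode (through its C=C bond or across the diene), or the silyloxydiene may aromatise at 110 °C before it is trapped. The fallback uses known chemistry and sets out from enone 10. Its kinetic lithium enolate (LiN(iPr)2, THF, −78 °C) is added to commercial but-2-ynal to give the beta-hydroxy ketone F1. Dess–Martin oxidation gives the alkynyl 1,3-diketone F2. Diethylamine adds to the ynone and lets the enol oxygen close 6-endo with loss of the amine, giving the 2-methyl pyranone F3. Deprotonation of its 2-methyl group (LiN(SiMe3)2, THF, −78 °C) and alkylation with bromide 15 gives 21, where the route resumes at step 15; step 13 is then not needed.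

2. Step 15. The electrophilic bromine may be consumed at the pyranone C3 position or on the aryl ring instead of the conjugated C7=C8 bond, or it may add with poor facial selectivity. The fallback sets out from 21 and accepts the aromatisation risk named in the overview. The mildest possible acetonide hydrolysis (acid resin in methanol or cold aqueous acetic acid) gives the 5,6-diol F4. Hydroxyl-directed peracid epoxidation (mCPBA, CH2Cl2), steered by the allylic C6 hydroxyl to its own face, gives the cis epoxy diol pivalate F5. K2CO3/MeOH removes the pivalate to give the epoxy diol phenol F6. Conc. HCl in THF opens the epoxide at C8 and gives target 26 directly.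

3. Step 13. The dienolate may alkylate at the alpha carbon or twice, or it may take the acyl group from the aryl pivalate. The fallback sets out from bromide 15. Gamma-alkylation of the dianion of commercial tert-butyl acetoacetate (LiN(iPr)2, 2 equiv, THF, 0 °C) gives the tert-butyl beta-keto ester F7. Acetone with trifluoroacetic anhydride and trifluoroacetic acid converts it into dioxinone 18, where the route resumes at step 14.

**Further compounds**

F1 | step 14 | (4R,5S)-6-(1-hydroxybut-2-ynyl)-4,5-(isopropylidenedioxy)cyclohex-2-en-1-one (new centres not defined) | O=C1C=C[C@H]2OC(C)(C)O[C@H]2C1C(O)C#CC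
F2 | step 14 | (4R,5S)-6-(but-2-ynoyl)-4,5-(isopropylidenedioxy)cyclohex-2-en-1-one (drawn as the diketone) | O=C1C=C[C@H]2OC(C)(C)O[C@H]2C1C(=O)C#CC
F3 | step 14 | (5S,6R)-5,6-(isopropylidenedioxy)-2-methyl-5,6-dihydro-4H-chromen-4-one | Cc1cc(=O)c2c(o1)C=C[C@H]3OC(C)(C)O[C@@H]23
F4 | step 15 | (5S,6R)-5,6-dihydroxy-2-[2-(4-methoxy-3-pivaloyloxyphenyl)ethyl]-5,6-dihydro-4H-chromen-4-one | COc1ccc(CCc2cc(=O)c3c(o2)C=C[C@@H](O)[C@H]3O)cc1OC(=O)C(C)(C)C
F5 | step 15 | 7,8-epoxy-5,6-dihydroxy tetrahydrochromenone pivalate (epoxide oxygen cis to both hydroxyls) | COc1ccc(CCc2cc(=O)c3c(o2)[C@H]4O[C@H]4[C@@H](O)[C@H]3O)cc1OC(=O)C(C)(C)C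
F6 | step 15 | 7,8-epoxy-5,6-dihydroxy-2-[2-(3-hydroxy-4-methoxyphenyl)ethyl]-5,6,7,8-tetrahydro-4H-chromen-4-one (epoxide oxygen cis to both hydroxyls) | COc1ccc(CCc2cc(=O)c3c(o2)[C@H]4O[C@H]4[C@@H](O)[C@H]3O)cc1O
F7 | step 13 | tert-butyl 5-(4-methoxy-3-pivaloyloxyphenyl)-3-oxopentanoate | COc1ccc(CCC(=O)CC(=O)OC(C)(C)C)cc1OC(=O)C(C)(C)C
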